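Remark on the chemistry: the (1R,2R) primary amine–thiourea of step 1 is assumed to add the malonate to the Si face of C4 of the enone; if the sense is the reverse, its (1S,2S) enantiomer is used and nothing else changes.

## The problem

Bisdehydroneotuberostemonine (34) is a pyrrole (N4, C3, C2, C1, C9a) whose N4–C9a edge is shared with an azepine (C5–C9) and whose C1–C9a edge is shared with a cyclohexane (C9, C10, C11, C12). C10 carries an ethyl group, C11/C12 carry a cis-fused γ-lactone (C11–O–C14(=O)–C13–C12, methyl on C13), and C3 carries a pendant γ-lactone (C18–O–C21(=O)–C20–C19, methyl on C20). There are seven stereocentres: C9–C12 contiguous on the cyclohexane, C13 in the fused lactone, and C18/C20 in the pendant lactone. The ethyl group is trans to the C9–C8 bond, while ethyl, the C11–O bond and the C12–C13 bond all lie on one face. H11, H12 and H13 are mutually cis, so the C13 methyl sits on the concave face of the bicyclic lactone. That is the less stable epimer, so it cannot be reached by equilibration or by methylating a finished lactone. C18 and C20 are insulated from the core by the flat pyrrole and must arrive enantiopure; C10 is the centre from which C9, C12 and C11 can be controlled. The pyrrole is electron-rich, the C18–O bond is a pyrrol-2-ylmethyl ester that can ionise under acid, and both lactone α-methyl centres are labile to strong base. The enabling feature is that N4–C9a=C1 is the N–C=C unit of a cyclic enaminone once C12 is a carbonyl, and C2/C3 with the lactone are the two carbons of an α-bromomethyl ketone.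

## Retrosynthesis

**34 to 32.** The fused lactone is opened at its C11–O–C14 ester bond and C11 is taken back to a ketone, so 34 comes from hydroxy ester 33 and that from keto ester 32. Methylating a finished, C13-unsubstituted lactone would add the methyl from the convex face and could not tell the two lactones apart. Forming the C11–O bond by hydroboration or epoxide opening would put oxygen anti to the ethyl group. Reduction of a C11 ketone by a bulky hydride is the operation that gives oxygen cis to both equatorial neighbours. Precursor 32 has one ring and one stereocentre fewer. The forward step must reduce the ketone but not the pendant lactone, and the alkoxide must close on the ester.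

**32 to 28 and 30.** The C12–C13 bond is cut between the ketone α-carbon and a lactate-derived electrophile. Ketone 28 has only a methylene at C12, and triflate 30 comes in one step from methyl (S)-lactate 29. This cut brings C13 in with fixed configuration (SN2 inversion) and leaves C12 as an enolisable centre that can be corrected afterwards. An aldol or Reformatsky construction would leave C13 uncontrolled. The forward reaction needs C-alkylation of a pyrrole-conjugated enolate and then the C12 epimer with the side chain cis to ethyl (epimer 31 to 32).

**28 to 22.** No skeletal bond is cut; the carbonyl is moved from C11 back to C12 through alcohol 27, alkene 25 and carbinol 23. This detour is the price of the pyrrole construction, which needs the carbonyl on C12. An elimination through a sulfonylhydrazone would need strong base and endanger C20, so reduction, dehydration under amine base, hydroboration and oxidation are preferred. The forward steps must avoid acid once the ring ketone is gone.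

**22 to 11 and 20.** The pyrrole is cut at C1–C2 and N4–C3. This is the only cut that removes the pyrrole and joins two fragments of similar size, each carrying its own stereocentres. The precursors are a bicyclic enaminone 11 with two stereocentres and a lactone bromomethyl ketone 20 with two. The forward reaction must alkylate carbon before nitrogen and must not enolise C18.

**11 to 1, 2 and 4.** The N–C9a bond is cut to amino dione 10, that is azido dione 9. The ring is then opened by a Claisen disconnection and decarboxylation to the malonate 6, from chloride 5, from Michael adduct 3, from enone 1, malonate 2 and dihalide 4. Adding the unsubstituted malonate first and alkylating afterwards is preferred to a Michael addition of the 2-alkylmalonate, because hindered malonates are poor donors in asymmetric conjugate additions. Only C10 has to be set by a catalyst; C9 is epimerisable in 9 and 11 and settles trans.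

**20 to 12.** The bromomethyl ketone is a one-carbon homologue of lactone acid 17. This is the diazotisation product of (2S,4S)-4-methylglutamic acid 16, reached from the cis-4-methyl pyroglutamate 14, its enaminone 13 and commercial N-Boc methyl L-pyroglutamate 12. Direct methylation of a glutamic-acid-derived lactone gives the trans isomer; hydrogenation of the exocyclic enaminone gives the cis one.

## Roads not taken

**Alternative 1:** Both N4–C bonds (to C9a and to C3) are cut, leading to an azido keto aldehyde A2 in which C11 is a dioxolane. Reduction of the azide with PPh3 and warming with AcOH would close azepine and pyrrole together in a Paal–Knorr condensation to ketal A1.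
- Merits: the closure is intramolecular and free of regiochemical questions, and the C11 oxygen is already in place, so no carbonyl transposition is needed. In this respect it is better than the chosen plan by about four steps.
- Weak points: A2 has four adjacent functionalised ring carbons with two differentiated carbonyls and is longer to make than 11. C3 is unsubstituted in A1, so the pendant lactone would have to be built afterwards on the electron-rich pyrrole, with C18 created by reagent control far from any stereocentre and C20 set cis after that.
- Comparison: the chosen plan pays for the transposition but installs the enantiopure pendant lactone in the ring-forming step and reaches its key precursors in five and four steps.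

**Alternative 2:** The C9–C10 bond is cut. A chiral BINOL-derived N-triflylphosphoramide would ionise racemic carbinol A4 to an azafulvenium ion, and the enol of the side-chain ketone would attack C9 to close the cyclohexanone A3.
- Merits: it is enantioconvergent, sets C9 and C10 in one catalytic step, places the ketone on C11 directly and leaves an ester on C3 as a handle. For the core it is shorter and more original than the chosen plan.
- Weak points: the C3 ester that tames the pyrrole also destabilises the cation. The ketone must enolise toward C10 although the C12 side is more acidic. Control of both centres by a chiral counter-anion in an intramolecular enol addition to a pyrrol-2-ylmethyl cation has no close precedent, so the central step would itself be a research problem. The pendant lactone would still have to be grown from the ester in several reagent-controlled steps.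
- Comparison: the chosen plan uses only known reaction types and takes C18 and C20 from the chiral pool.

**Alternative 3:** The C1–C12 bond is cut. Sc(OTf)3 would activate the α-methylbutenolide of the tethered pyrrole A6, and C1 would add to C12, closing the cyclohexane and, after protonation at C13, giving the tetracyclic lactone A5.
- Merits: it forms the ring, C12, C13 and the finished fused lactone in one step. The tether enforces the cis fusion, and protonation from the convex face would give the required concave methyl. For the fused lactone it is clearly shorter: no transposition, no lactate alkylation, no hydride step.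
- Weak points: A6 needs C9, C10 and C11 set in an open-chain precursor, so the stereochemical work is moved forward, not removed. An α-methylbutenolide is a poor acceptor, and the free α-position C3 is the most nucleophilic site of the pyrrole, so intermolecular reaction competes. C13 may equilibrate under the Lewis acid. The pendant lactone must still be attached to C3 afterwards.
- Comparison: the chosen plan offers convergent delivery of the pendant lactone and simple, robust precursors.

Key step: step 10

## Route

Step 1
Reactants: 1 (E)-hex-3-en-2-one; 2 dimethyl malonate
Product: 3 dimethyl 2-[(3S)-5-oxohexan-3-yl]propanedioate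
Conditions: 1-[(1R,2R)-2-aminocyclohexyl]-3-[3,5-bis(trifluoromethyl)phenyl]thiourea (10 mol %), PhCO2H (10 mol %), 2 (2 equiv), toluene, 23 °C
Reagents that add atoms: none
Why: Iminium activation of the enone by the primary amine with thiourea binding of the malonate is an established organocatalytic Michael addition of malonates to acyclic enones; attack on the Si face of C4 sets the S centre that becomes C10.

Step 2
Reactants: 3 dimethyl 2-[(3S)-5-oxohexan-3-yl]propanedioate; 4 1-bromo-4-chlorobutane
Product: 5 dimethyl 2-(4-chlorobutyl)-2-[(3S)-5-oxohexan-3-yl]propanedioate
Conditions: NaH, DMF, 0 °C; then 4 (3 equiv), 0 → 40 °C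
Reagents that add atoms: none
Why: The malonate C–H is by far the most acidic site, so its sodium enolate is alkylated at carbon by the bromide end of 4 while the chloride is kept (malonic ester alkylation of a 2-sec-alkylmalonate). Without free alkoxide the methyl ketone is not enolised enough to start the Claisen closure.

Step 3
Reactants: 5 dimethyl 2-(4-chlorobutyl)-2-[(3S)-5-oxohexan-3-yl]propanedioate
Product: 6 dimethyl 2-(4-azidobutyl)-2-[(3S)-5-oxohexan-3-yl]propanedioate
Conditions: NaN3, DMF, 60 °C
Reagents that add atoms: sodium azide, [Na+].[N-]=[N+]=[N-]
Why: SN2 displacement of the primary chloride by azide in a dipolar aprotic solvent; the azide tolerates the alkoxide and acid of the next step.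

Step 4
Reactants: 6 dimethyl 2-(4-azidobutyl)-2-[(3S)-5-oxohexan-3-yl]propanedioate
Product: 9 (4R,5S)-4-(4-azidobutyl)-5-ethylcyclohexane-1,3-dione, via β-keto ester 7 (not isolated), via β-keto acid 8 (not isolated)
Conditions: NaOMe, MeOH, 65 °C; then aq NaOH, 65 °C; then aq HCl to pH 1, 60 °C
Reagents that add atoms: none
Why: The methyl ketone enolate attacks one malonate ester (Claisen closure to the cyclohexane-1,3-dione), the remaining ester is saponified and the β-keto acid loses CO2 on acidification, the classical route to 4-substituted cyclohexane-1,3-diones. C4 is epimerisable and should settle trans to the ethyl group with both substituents equatorial.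

Step 5
Reactants: 9 (4R,5S)-4-(4-azidobutyl)-5-ethylcyclohexane-1,3-dione
Product: 11 (5aR,6S)-6-ethyl-1,2,3,4,5,5a,6,7-octahydro-8H-1-benzazepin-8-one, via amino dione 10 (not isolated)
Conditions: H2 (1 atm), Pd/C, MeOH, 23 °C; then AcOH (cat.), toluene (0.02 M), 110 °C, Dean–Stark
Reagents that add atoms: none
Why: Hydrogenolysis of the azide gives the primary amine, which condenses with the nearer carbonyl of the vinylogous acid to the seven-membered vinylogous amide (enaminone formation with azeotropic removal of water). C5a can equilibrate through the imine–enamine tautomers and should rest trans to ethyl; any cis isomer is removed by crystallisation or chromatography.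

Step 6
Reactants: 12 1-tert-butyl 2-methyl (2S)-5-oxopyrrolidine-1,2-dicarboxylate
Product: 13 1-tert-butyl 2-methyl (2S,4E)-4-[(dimethylamino)methylidene]-5-oxopyrrolidine-1,2-dicarboxylate
Conditions: t-BuOCH(NMe2)2, DME, 75 °C
Reagents that add atoms: tert-butoxybis(dimethylamino)methane, CN(C)C(OC(C)(C)C)N(C)C
Why: The activated C4 methylene of the N-Boc lactam condenses with the aminal ester to the E-enaminone (Bredereck aminomethylenation); C2 is not touched.

Step 7
Reactants: 13 1-tert-butyl 2-methyl (2S,4E)-4-[(dimethylamino)methylidene]-5-oxopyrrolidine-1,2-dicarboxylate
Product: 14 1-tert-butyl 2-methyl (2S,4S)-4-methyl-5-oxopyrrolidine-1,2-dicarboxylate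
Conditions: H2 (3 atm), Pd/C, i-PrOH, 23 °C
Reagents that add atoms: none
Why: Hydrogenation with loss of dimethylamine passes through the exocyclic methylene lactam, which is saturated from the face opposite the C2 ester, so the methyl ends cis to the ester (heterogeneous hydrogenation–hydrogenolysis known for this lactam).

Step 8
Reactants: 14 1-tert-butyl 2-methyl (2S,4S)-4-methyl-5-oxopyrrolidine-1,2-dicarboxylate
Product: 17 (2S,4S)-4-methyl-5-oxooxolane-2-carboxylic acid, via N-Boc diacid 15 (not isolated), via amino diacid hydrochloride 16 (not isolated)
Conditions: LiOH, THF/H2O, 0 → 23 °C; then 4 M HCl, 50 °C; then NaNO2, H2O, 0 → 23 °C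
Reagents that add atoms: lithium hydroxide, [Li+].[OH-]; water, O
Why: Hydroxide opens the activated N-Boc lactam and the ester, and acid removes the Boc group. Diazotisation of the amino acid proceeds through the α-lactone with double inversion, so the 5-carboxylate closes the γ-lactone with net retention at C2, as in the conversion of glutamic acid itself.

Step 9
Reactants: 17 (2S,4S)-4-methyl-5-oxooxolane-2-carboxylic acid
Product: 20 (3S,5S)-5-(2-bromoacetyl)-3-methyloxolan-2-one, via acid chloride 18 (not isolated), via diazoketone 19 (not isolated)
Conditions: (COCl)2, DMF (cat.), CH2Cl2, 0 → 23 °C; then Me3SiCHN2, MeCN/THF, 0 °C; then 48% aq HBr, 0 °C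
Reagents that add atoms: (trimethylsilyl)diazomethane, C[Si](C)(C)C=[N+]=[N-]; hydrogen bromide, Br
Why: Acid chloride formation, acylation of the diazoalkane and HBr cleavage of the diazoketone (Arndt–Eistert-type route to a bromomethyl ketone) add one carbon without base, so the α-acyloxy centre is not enolised.

Step 10
Reactants: 11 (5aR,6S)-6-ethyl-1,2,3,4,5,5a,6,7-octahydro-8H-1-benzazepin-8-one; 20 (3S,5S)-5-(2-bromoacetyl)-3-methyloxolan-2-one
Product: 22 C12 ketone of the pyrrole–azepine–cyclohexane tricycle bearing the pendant lactone on C3, via C-alkylated enaminone 21 (not isolated)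
Conditions: NaHCO3, MeCN, 23 → 60 °C
Reagents that add atoms: none
Why: The enaminone is a vinylogous amide whose α-carbon (C9 of 11, the future C1) is its soft nucleophilic site; it displaces bromide from 20 by SN2 to give the 1,4-dicarbonyl-type intermediate 21, with NaHCO3 taking up the HBr. The secondary enamine nitrogen of 21 then adds to the side-chain ketone (5-exo-trig) and loss of water from the hemiaminal aromatises the ring, so the C1–C2 and N4–C3 bonds and the pyrrole form in one flask. The closest known reaction is the Hantzsch-type annulation of cyclic 3-aminocyclohex-2-enones, including N-substituted ones, with α-haloketones to 4-oxo-4,5,6,7-tetrahydroindoles. No stereocentre is created; C9, C10, C18 and C20 are carried through. The step needs alkylation at carbon before nitrogen, which places the lactone on the pyrrole α-carbon; the α-carbon is the more reactive site of a vinylogous amide toward a soft alkyl halide and the ring nitrogen is a hindered secondary N–H. It also needs the α-acyloxy ketone centre C18 to survive, which the weak, poorly soluble base and the fast aromatisation (which removes the enolisable ketone) should secure. Closure through the ring carbonyl oxygen to a furan is an acid-promoted path and is not expected under bicarbonate.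

Step 11
Reactants: 22 C12 ketone of the tricycle bearing the pendant lactone
Product: 23 C12 carbinol
Conditions: NaBH4, MeOH/THF (1:4), 0 → 23 °C
Reagents that add atoms: none
Why: Borohydride 1,2-reduction of the pyrrole-conjugated ketone is faster than attack on the γ-lactone at this temperature, and under these basic conditions the N-alkylpyrrole carbinol does not ionise. Either carbinol epimer serves; the one drawn arises from axial attack.

Step 12
Reactants: 23 C12 carbinol
Product: 25 C11=C12 alkene (vinylpyrrole), via C12 mesylate 24 (not isolated)
Conditions: MsCl, Et3N, CH2Cl2 (0.02 M), −20 → 23 °C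
Reagents that add atoms: none
Why: The pyrrol-3-ylmethyl mesylate ionises at once and the amine removes a C11 proton, the only β-hydrogens available (dehydration through the sulfonate under basic conditions). The acid-labile C18–O bond never meets acid.

Step 13
Reactants: 25 C11=C12 alkene
Product: 27 C11 alcohol with hydroxyl trans to ethyl, via C11 alkylborane 26 (not isolated)
Conditions: BH3·THF, THF, 0 °C; then NaBO3·4H2O, H2O, 23 °C
Reagents that add atoms: sodium perborate, [Na+].[O-]OB=O
Why: syn-Hydroboration puts boron on C11, the electron-rich terminus of the pyrrole-conjugated alkene, as with electron-rich styrenes (anti-Markovnikov hydroboration–oxidation); perborate oxidises the C–B bond with retention under conditions that spare the lactone. The carbinol centre, expected anti to ethyl, is removed in step 14.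

Step 14
Reactants: 27 C11 alcohol
Product: 28 C11 ketone with C12 methylene
Conditions: Dess–Martin periodinane, NaHCO3, CH2Cl2, 0 °C
Reagents that add atoms: none
Why: Buffered Dess–Martin oxidation of the secondary alcohol gives the β-pyrrolyl ketone without acid or base strong enough to ionise C18 or epimerise C10; the ketone is used at once.

Step 15
Reactants: 29 methyl (2S)-2-hydroxypropanoate
Product: 30 methyl (2S)-2-{[(trifluoromethyl)sulfonyl]oxy}propanoate
Conditions: Tf2O, 2,6-lutidine, CH2Cl2, −78 → 0 °C
Reagents that add atoms: trifluoromethanesulfonic anhydride, O=S(=O)(OS(=O)(=O)C(F)(F)F)C(F)(F)F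
Why: O-Sulfonylation of the secondary alcohol breaks no bond to the stereocentre; the triflate is used fresh.

Step 16
Reactants: 28 C11 ketone; 30 methyl (2S)-2-{[(trifluoromethyl)sulfonyl]oxy}propanoate
Product: 31 C12-alkylated keto ester with the (S)-1-methoxy-1-oxopropan-2-yl group trans to ethyl
Conditions: LiN(SiMe3)2 (1.05 equiv), THF, −78 °C; then 30, −78 → −40 °C
Reagents that add atoms: none
Why: The C12 protons, flanked by ketone and pyrrole, are removed selectively, and the conjugated enolate displaces the α-triflyloxy ester by SN2 with inversion (enolate alkylation with a lactate triflate), which fixes C13 as S. Attack anti to the ethyl group is expected to give mainly the C12 epimer drawn; either epimer serves in step 17.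

Step 17
Reactants: 31 C12-alkylated keto ester
Product: 32 C12 epimer with the side chain cis to ethyl
Conditions: DBU (0.3 equiv), CH2Cl2, 23 °C
Reagents that add atoms: none
Why: C12–H is acidic enough for DBU to equilibrate it, while the ester and lactone α-centres are not touched (base-mediated epimerisation). Only the epimer with the side chain cis to ethyl can hold all three ring substituents equatorial, so it should predominate.

Step 18
Reactants: 32 keto ester with the side chain cis to ethyl
Product: 34 bisdehydroneotuberostemonine, via C11 hydroxy ester 33 (not isolated)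
Conditions: LiBH(s-Bu)3 (1.2 equiv), THF, −78 → 0 °C; then aq NH4Cl
Reagents that add atoms: none
Why: The bulky hydride attacks the C11 ketone from the equatorial direction, giving the axial alkoxide cis to both equatorial neighbours. On warming, this alkoxide closes the cis-fused γ-lactone on the methyl ester (5-exo-trig lactonisation); the pendant lactone is not reduced at low temperature.

## Compound list

1 | (E)-hex-3-en-2-one | CC/C=C/C(C)=O | starting material
2 | dimethyl malonate | COC(=O)CC(=O)OC | starting material
3 | dimethyl 2-[(3S)-5-oxohexan-3-yl]propanedioate | CC[C@@H](CC(C)=O)C(C(=O)OC)C(=O)OC | intermediate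
4 | 1-bromo-4-chlorobutane | ClCCCCBr | starting material
5 | dimethyl 2-(4-chlorobutyl)-2-[(3S)-5-oxohexan-3-yl]propanedioate | CC[C@@H](CC(C)=O)C(CCCCCl)(C(=O)OC)C(=O)OC | intermediate
6 | dimethyl 2-(4-azidobutyl)-2-[(3S)-5-oxohexan-3-yl]propanedioate | CC[C@@H](CC(C)=O)C(CCCCN=[N+]=[N-])(C(=O)OC)C(=O)OC | intermediate
7 | methyl (6S)-1-(4-azidobutyl)-6-ethyl-2,4-dioxocyclohexane-1-carboxylate, C1 epimers, formed as its sodium enolate | CC[C@H]1CC(=O)CC(=O)C1(CCCCN=[N+]=[N-])C(=O)OC | intermediate
8 | (6S)-1-(4-azidobutyl)-6-ethyl-2,4-dioxocyclohexane-1-carboxylic acid, C1 epimers | CC[C@H]1CC(=O)CC(=O)C1(CCCCN=[N+]=[N-])C(=O)O | intermediate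
9 | (4R,5S)-4-(4-azidobutyl)-5-ethylcyclohexane-1,3-dione | CC[C@H]1CC(=O)CC(=O)[C@@H]1CCCCN=[N+]=[N-] | intermediate
10 | (4R,5S)-4-(4-aminobutyl)-5-ethylcyclohexane-1,3-dione | CC[C@H]1CC(=O)CC(=O)[C@@H]1CCCCN | intermediate
11 | (5aR,6S)-6-ethyl-1,2,3,4,5,5a,6,7-octahydro-8H-1-benzazepin-8-one (enaminone, ethyl trans to the azepine C5) | CC[C@H]1CC(=O)C=C2NCCCC[C@H]12 | intermediate
12 | 1-tert-butyl 2-methyl (2S)-5-oxopyrrolidine-1,2-dicarboxylate | COC(=O)[C@@H]1CCC(=O)N1C(=O)OC(C)(C)C | starting material
13 | 1-tert-butyl 2-methyl (2S,4E)-4-[(dimethylamino)methylidene]-5-oxopyrrolidine-1,2-dicarboxylate | COC(=O)[C@@H]1C/C(=C\N(C)C)C(=O)N1C(=O)OC(C)(C)C | intermediate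
14 | 1-tert-butyl 2-methyl (2S,4S)-4-methyl-5-oxopyrrolidine-1,2-dicarboxylate | COC(=O)[C@@H]1C[C@H](C)C(=O)N1C(=O)OC(C)(C)C | intermediate
15 | (2S,4S)-2-[(tert-butoxycarbonyl)amino]-4-methylpentanedioic acid | OC(=O)[C@@H](NC(=O)OC(C)(C)C)C[C@H](C)C(=O)O | intermediate
16 | (2S,4S)-2-amino-4-methylpentanedioic acid hydrochloride | OC(=O)[C@@H](N)C[C@H](C)C(=O)O.Cl | intermediate
17 | (2S,4S)-4-methyl-5-oxooxolane-2-carboxylic acid | OC(=O)[C@@H]1C[C@H](C)C(=O)O1 | intermediate
18 | (2S,4S)-4-methyl-5-oxooxolane-2-carbonyl chloride | ClC(=O)[C@@H]1C[C@H](C)C(=O)O1 | intermediate
19 | (3S,5S)-5-(2-diazoacetyl)-3-methyloxolan-2-one | [N-]=[N+]=CC(=O)[C@@H]1C[C@H](C)C(=O)O1 | intermediate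
20 | (3S,5S)-5-(2-bromoacetyl)-3-methyloxolan-2-one | BrCC(=O)[C@@H]1C[C@H](C)C(=O)O1 | intermediate
21 | (5aR,6S)-6-ethyl-9-{2-[(2S,4S)-4-methyl-5-oxooxolan-2-yl]-2-oxoethyl}-1,2,3,4,5,5a,6,7-octahydro-8H-1-benzazepin-8-one | CC[C@H]1CC(=O)C(CC(=O)[C@@H]3C[C@H](C)C(=O)O3)=C2NCCCC[C@H]12 | intermediate
22 | tricyclic pyrrole ketone: C12 ketone, C11 methylene, ethyl on C10 trans to C9–C8, (2S,4S)-4-methyl-5-oxooxolan-2-yl on C3 | CC[C@H]1CC(=O)c2cc([C@@H]3C[C@H](C)C(=O)O3)n3c2[C@@H]1CCCC3 | intermediate
23 | C12 carbinol of 22 (drawn as the epimer with hydroxyl cis to ethyl; the other epimer is equally usable) | CC[C@H]1C[C@@H](O)c2cc([C@@H]3C[C@H](C)C(=O)O3)n3c2[C@@H]1CCCC3 | intermediate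
24 | C12 methanesulfonate of 23 | CC[C@H]1C[C@@H](OS(C)(=O)=O)c2cc([C@@H]3C[C@H](C)C(=O)O3)n3c2[C@@H]1CCCC3 | intermediate
25 | C11=C12 alkene (vinylpyrrole) | CC[C@H]1C=Cc2cc([C@@H]3C[C@H](C)C(=O)O3)n3c2[C@@H]1CCCC3 | intermediate
26 | C11 alkylborane, boron trans to ethyl (drawn as the monoalkylborane) | CC[C@H]1[C@H](B)Cc2cc([C@@H]3C[C@H](C)C(=O)O3)n3c2[C@@H]1CCCC3 | intermediate
27 | C11 alcohol, hydroxyl trans to ethyl | CC[C@H]1[C@H](O)Cc2cc([C@@H]3C[C@H](C)C(=O)O3)n3c2[C@@H]1CCCC3 | intermediate
28 | C11 ketone with C12 methylene (transposed ketone) | CC[C@H]1C(=O)Cc2cc([C@@H]3C[C@H](C)C(=O)O3)n3c2[C@@H]1CCCC3 | intermediate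
29 | methyl (2S)-2-hydroxypropanoate (methyl (S)-lactate) | C[C@H](O)C(=O)OC | starting material
30 | methyl (2S)-2-{[(trifluoromethyl)sulfonyl]oxy}propanoate | C[C@H](OS(=O)(=O)C(F)(F)F)C(=O)OC | intermediate
31 | C11 ketone carrying (S)-CH(CH3)CO2CH3 on C12, side chain trans to ethyl | CC[C@H]1C(=O)[C@H]([C@H](C)C(=O)OC)c2cc([C@@H]3C[C@H](C)C(=O)O3)n3c2[C@@H]1CCCC3 | intermediate
32 | C12 epimer of 31, side chain cis to ethyl | CC[C@H]1C(=O)[C@@H]([C@H](C)C(=O)OC)c2cc([C@@H]3C[C@H](C)C(=O)O3)n3c2[C@@H]1CCCC3 | intermediate
33 | C11 hydroxy ester, hydroxyl cis to ethyl and to the C12 side chain (formed as its lithium alkoxide) | CC[C@H]1[C@@H](O)[C@@H]([C@H](C)C(=O)OC)c2cc([C@@H]3C[C@H](C)C(=O)O3)n3c2[C@@H]1CCCC3 | intermediate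
34 | bisdehydroneotuberostemonine (9R,10R,11R,12S,13S,18S,20S in the labels used here) | CC[C@H]1[C@H]2OC(=O)[C@@H](C)[C@H]2c2cc([C@@H]3C[C@H](C)C(=O)O3)n3c2[C@@H]1CCCC3 | target

## Step count and risks

Total: 18 steps. Longest linear sequence: 13 steps (steps 1–5, 10–14 and 16–18) from 1 and 2.

**Step 10 (key step).** The most likely failure is alkylation at nitrogen before carbon, which would give the pyrrole with the lactone on the β-carbon. A second is slow ring closure, during which the α-acyloxy ketone centre C18 could enolise and lose its configuration. The fallback removes nitrogen from the alkylation. It sets out from azido dione 9 and bromoketone 20: C-alkylation of the dione at C2 (K2CO3, CHCl3, 23 °C) gives the triketo azide F1. Hydrogenation of the azide over Pd/C and warming with AcOH in toluene then closes azepine and pyrrole in a Paal–Knorr condensation by way of 21, returning to the route at 22.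

**Step 17.** The equilibrium at C12 may not favour the needed epimer, because the equatorial side chain lies next to the pyrrole C2–H and to the carbonyl group, which lowers the usual equatorial preference. The fallback replaces thermodynamic by kinetic control. It sets out from 31 (or the mixture of epimers): KN(SiMe3)2 in THF at −78 °C gives the potassium enolate F2, which is quenched with 2,6-di-tert-butyl-4-methylphenol. The proton should arrive on the face away from the ethyl group, as the electrophile does in step 16, which gives 32.

**Step 16.** O-alkylation of the delocalised lithium enolate, or elimination of triflic acid from the hindered secondary triflate, may compete with C-alkylation. The fallback changes the nucleophile to a neutral enamine. It sets out from 28: pyrrolidine in MeOH at 23 °C gives the conjugated pyrrolidine enamine F3, which is alkylated at C12 by 30 in MeCN to the iminium triflate F4. Hydrolysis in aqueous acetate buffer gives 31.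

**Step 12 (with step 11).** Ionisation of the mesylate gives a pyrrole-stabilised cation that may be attacked by the free C2 position of a second molecule (oligomerisation) before it loses a proton, and the preceding reduction may be slow enough for the lactone to be attacked. The fallback avoids both the carbinol and the cation. It sets out from 22: Tf2O and 2,6-di-tert-butyl-4-methylpyridine in CH2Cl2 give the dienyl triflate F5, and reduction with Pd(OAc)2, PPh3, HCO2H and Bu3N in DMF at 60 °C gives 25.

**Step 1.** The enantioselectivity may be too low with a purely aliphatic enone. The fallback forms the same C–C bond from the other side. It sets out from 2: Knoevenagel condensation with propanal (piperidine, AcOH) gives dimethyl 2-propylidenepropanedioate F6. A Mukaiyama–Michael addition of 2-(trimethylsilyloxy)propene catalysed by Cu(t-Bu-box)(SbF6)2 (one enantiomer, chosen as the sense requires), followed by desilylation on work-up, gives 3.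

## Further compounds

F1 | step 10 | (4R,5S)-4-(4-azidobutyl)-5-ethyl-2-{2-[(2S,4S)-4-methyl-5-oxooxolan-2-yl]-2-oxoethyl}cyclohexane-1,3-dione | CC[C@H]1CC(=O)C(CC(=O)[C@@H]2C[C@H](C)C(=O)O2)C(=O)[C@@H]1CCCCN=[N+]=[N-]
F2 | step 17 | potassium C11–C12 enolate of keto ester 31 | CC[C@H]1C([O-])=C([C@H](C)C(=O)OC)c2cc([C@@H]3C[C@H](C)C(=O)O3)n3c2[C@@H]1CCCC3.[K+]
F3 | step 16 | C11 pyrrolidine enamine of ketone 28 (C11=C12) | CC[C@H]1C(N2CCCC2)=Cc2cc([C@@H]4C[C@H](C)C(=O)O4)n3c2[C@@H]1CCCC3
F4 | step 16 | C12-alkylated C11 pyrrolidinium (iminium) triflate, C12 epimers | CC[C@H]1C(=[N+]2CCCC2)C([C@H](C)C(=O)OC)c2cc([C@@H]4C[C@H](C)C(=O)O4)n3c2[C@@H]1CCCC3.[O-]S(=O)(=O)C(F)(F)F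
F5 | step 12 | C12 enol triflate of ketone 22 (C11=C12) | CC[C@H]1C=C(OS(=O)(=O)C(F)(F)F)c2cc([C@@H]3C[C@H](C)C(=O)O3)n3c2[C@@H]1CCCC3
F6 | step 1 | dimethyl 2-propylidenepropanedioate | CCC=C(C(=O)OC)C(=O)OC
A1 | alternative 1 | tricyclic pyrrolo-azepine with C11 dioxolane | CC[C@H]1C2(OCCO2)Cc2ccn3c2[C@@H]1CCCC3
A2 | alternative 1 | azido keto aldehyde with C11 dioxolane | CC[C@H]1C2(OCCO2)CC(CC=O)C(=O)[C@@H]1CCCCN=[N+]=[N-]
A3 | alternative 2 | tricyclic C11 ketone with tert-butyl ester on C3 | CC[C@H]1C(=O)Cc2cc(C(=O)OC(C)(C)C)n3c2[C@@H]1CCCC3
A4 | alternative 2 | racemic C9 carbinol of the pyrrolo-azepine with a 2-oxopentyl chain on C1 | CCCC(=O)Cc1cc(C(=O)OC(C)(C)C)n2CCCCC(O)c12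
A5 | alternative 3 | tetracyclic core with fused lactone, C3 unsubstituted | CC[C@H]1[C@H]2OC(=O)[C@@H](C)[C@H]2c2ccn3c2[C@@H]1CCCC3
A6 | alternative 3 | pyrrolo-azepine tethered to the α-methylbutenolide | CC[C@@H]([C@H]1OC(=O)C(C)=C1)[C@H]1CCCCn2cccc12
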